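## Analysis of the target

The target 22 is 8-(3,4-dimethoxyphenyl)-2,6-dimethoxynaphthalene-1,4-dione. It has a quinone ring A (C1 to C4, methoxy on C2), a fused benzo ring B (C4a, C5 to C8, C8a; methoxy on C6, aryl on C8) and a pendant 3,4-dimethoxyphenyl ring C. There is no stereocentre, and because ring C has no ortho substituent the C8–aryl bond is not a stable axis, so the problem is purely one of regiochemistry. The sensitive group is the 2-methoxyquinone, a vinylogous ester that exchanges its methoxy group with nucleophiles and is labile to base and to redox reagents; it is best unmasked in the last step. The difficulty is the fixed relation of three groups across two rings: ring C is peri to the C1 carbonyl, which is the carbonyl next to the methoxylated C2, and meta to the C6 methoxy group. Substitution or peri cross-coupling on a preformed naphthalene does not give this pattern cleanly. The strategy rests on ring B: C8 (with ring C) and C5 are 1,4-related through C8a–C4a, and C6(OMe)–C7(H) is a two-carbon unit at the oxidation level of an alkyne with an ether on one end. Ring B is therefore what remains when a fused 2-pyranone carrying ring C on its C1 takes up a methoxy alkyne across C1 and C4 and gives up its O–C(=O) bridge; ring A, masked as a 1,2,4-trimethoxybenzene, maps onto 2,4,5-trimethoxybenzaldehyde 1.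

## Retrosynthetic reasoning

From 22 to 21. The first step back cuts no carbon–carbon bond. The two carbonyl groups of ring A are traced to the para-related methyl ethers at C1 and C4 of the tetramethoxynaphthalene 21. The quinone would not survive organometallic, basic or hot conditions, whereas the ether form does, so a robust, fully aromatic intermediate is gained. The forward reaction has to oxidise only the most electron-rich ring, at the para pair and not at the C1/C2 ortho pair, and leave ring C and the C6 ether alone.

From 21 to 15 and 19. Ring B is opened at C7–C8 and C5–C6, and C8 and C5 are rejoined through an O–C(=O) bridge. This gives the 1-aryl-2-benzopyran-3-one 15 (its C1 is C8 of 21, its C4 is C5) and the ynol ether 19, with the bridged lactone 20 between them. The cut is made here because ring C is then already on the carbon that becomes C8, so no aryl group has to be forced into a peri position later, and because 19 brings C6 in as an aryl methyl ether at its final oxidation level. A cut at the C8–aryl bond would need a naphthalene with a leaving group exactly at C8 and differentiated oxygens elsewhere, which is no easier to make than 21. The forward reaction must be a regioselective [4+2] addition, CH end of 19 to C1 of 15, followed by decarboxylation.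

From 15 to 13. The lactone C–O bond at C1 is cut, which reveals the keto acid 13; the mixed anhydride 14 is its activated form. Only a cyclodehydration is needed in the forward direction, so every carbon of 15 is already present in 13 and the ortho-quinoid system is generated one step before it is used.

From 13 to 10. The two carbonyl carbons of 13 are reconnected as a double bond, by way of the aldehyde 12 and the diol 11, to give the 3-arylindene 10. The detour through a five-membered ring is made for regiochemical reasons. An intermolecular acylation of a ring that already carries the acetic acid chain would have to prefer the position ortho to a single methoxy group over the position flanked by two. In 10 the 1,2-relation of the aroyl carbon and the CH2 carbon is built into the ring. The forward reaction is an oxidative cleavage of one trisubstituted alkene beside two electron-rich arenes, then an aldehyde-to-acid oxidation.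

From 10 to 6 and 7. The bond between C3 of the indene and ring C is cut, which leads to the indanone 6 and the aryl bromide 7 through the Grignard reagent 8 and the carbinol 9. This is the point where ring C enters; carbonyl addition followed by dehydration is the shortest way to a 3-arylindene.

From 6 to 1 and 2. The aryl–carbonyl bond of 6 is cut (intramolecular acylation of the acid 5), and the chain is traced through the cinnamic acid 4 and the arylidene malonic acid 3 to aldehyde 1 and malonic acid 2. In 5 only one ring position next to the chain is free, so the ring closure cannot go astray, and the 2,4,5-trimethoxy pattern of 1 becomes the 1,2,4-pattern of ring A without further adjustment.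

From 19 to 16. The ynol ether is taken back to the chloroacetal 16 by two eliminations, through 17 and the acetylide 18; 19 is made when needed and not stored.

## Alternatives that were turned down

Alternative 1: Ring B is cut at C4a–C5 and C8–C8a, which leads to 2-methoxy-1,4-benzoquinone A1 as dienophile and the (E)-1-aryl-3-silyloxybutadiene A2 as diene. In the forward sense the two would combine thermally at the unsubstituted double bond of A1 to give the racemic endo adduct A3, with the hydrogens at C4a, C8 and C8a all cis.
- For: both partners are one or two steps from commercial material, the union is a standard quinone Diels–Alder reaction, and the plan is more convergent than the chosen one. The orientation is also reasonable: the aryl and silyloxy groups both make the CH2 terminus of A2 the nucleophilic end, and this end should seek the quinone carbon β to the C1 carbonyl, the more ketone-like of the two.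
- Against: that orientation rests on a modest difference between two carbonyl groups. A3 is four hydrogen atoms away from the naphthoquinone oxidation level, so three stereocentres are made only to be erased. The C6 oxygen arrives as a silyl ether, so a desilylation and an O-methylation would have to be run on a 2-methoxyquinone, the group that tolerates base and nucleophiles least.
- Comparison: on step count this alternative is the stronger one (about seven operations against ten). The chosen strategy offers instead a ring B that is formed directly as an arene with the C6 methyl ether in place, a regiochemical bias in which polarity and sterics act together, and a quinone that appears only in the last step. The price is a less precedented key step.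

Alternative 2: Ring B is cut at C4a–C5 and C6–C7, which gives the vinylquinone A4, 2-[1-(3,4-dimethoxyphenyl)ethenyl]-6-methoxy-1,4-benzoquinone, as an electron-poor diene and 1,1-dimethoxyethene A5 as the two-carbon partner. In the forward sense A5 would add across the free quinone carbon next to the vinyl group and the vinyl CH2, and tautomerisation would give the dihydronaphthalenediol A6 with a dimethyl ketal at C6. Loss of one ketal methoxy group and oxidation of the hydroquinone would complete 22.
- For: like 19, A5 brings C6 in at the right oxidation level and already as a methyl ether. A5 is far easier to obtain and handle than 19, and on that point the alternative is stronger. Only two mild operations follow the key step.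
- Against: the effort moves into A4, whose 1,1-diarylethene skeleton with a 2,3,5-trioxygenated ring needs a regiocontrolled synthesis about as long as that of 15. Vinylquinones dimerise readily, because one molecule can act as diene and another as dienophile. The strongly nucleophilic A5 can also add in conjugate fashion to the other free quinone position, react by [2+2] addition or transfer an electron.
- Comparison: the polar logic is the same as in the chosen route. There, however, the reactive diene is a lactone-held quinodimethane reached by robust steps, and no quinone is present when the carbon–carbon bonds are made. The end-games are equally short.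

Alternative 3: Ring B is cut at C6–C7 and C8–C8a, which leads to 2-(2,4,5-trimethoxyphenyl)acetyl chloride A7 and 4-ethynyl-1,2-dimethoxybenzene A8. Under a stoichiometric strong Lewis acid at low temperature the acylium ion from A7 would add to the terminal alkyne carbon, and the aryl-stabilised vinyl cation would close onto the arene to give the naphthol A9. O-Methylation of A9 gives 21, and the final oxidation gives 22.
- For: this is the shortest plan of all, about four steps against ten, and on step economy it is clearly stronger. Ring B is born aromatic with its oxygen on C6, and the direction of addition to the alkyne is unambiguous.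
- Against: the risk is concentrated in one step with little room to tune it.
  - The vinyl cation must attack the ring position ortho to a single methoxy group, while the ipso carbon is para to a methoxy group, so spirocyclisation with dealkylation and capture by chloride compete.
  - A strong Lewis acid coordinates to and can cleave some of the five aryl ethers.
  - The acylium ion of A7 is prone to decarbonylation to a highly stabilised benzyl cation, and to intermolecular acylation at the doubly activated position of a second molecule or on the ring of A8.
  - A8 itself oligomerises under these conditions.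
- Comparison: the chosen route engages the same ring position in an intramolecular five-ring acylation early, on cheap material (step 3), and forms ring B under neutral thermal conditions. A9 is also the compound through which the fallback for the key step returns to the route, there reached by a base-mediated closure.

Key step: step 9

Assumption: ynol ether 19 is prepared on the day of use and handled only as a cold toluene solution behind a shield, and pyranone 15 is taken to be isolable under anhydrous conditions, as 1-aryl members of this class generally are.

## Route

Step 1
Reactants: 1 2,4,5-trimethoxybenzaldehyde; 2 malonic acid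
Product: 4 (E)-3-(2,4,5-trimethoxyphenyl)prop-2-enoic acid, via arylidene malonic acid 3 (not isolated)
Conditions: pyridine, piperidine (cat.), 95 °C; then aq. HCl
Reagents that add atoms: none
Why: Knoevenagel–Doebner condensation: the arylidene malonic acid 3 loses CO2 in hot pyridine and should give the more stable E acid (the geometry is erased in step 2 in any case).

Step 2
Reactants: 4 (E)-3-(2,4,5-trimethoxyphenyl)prop-2-enoic acid
Product: 5 3-(2,4,5-trimethoxyphenyl)propanoic acid
Conditions: H2 (1 atm), 10% Pd/C, EtOAc/MeOH, rt
Reagents that add atoms: none
Why: Catalytic hydrogenation of the conjugated C=C bond; the arene, the ethers and the acid are inert under these conditions.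

Step 3
Reactants: 5 3-(2,4,5-trimethoxyphenyl)propanoic acid
Product: 6 4,6,7-trimethoxy-2,3-dihydro-1H-inden-1-one
Conditions: Eaton's reagent (P2O5 in MeSO3H), rt to 50 °C, dilute
Reagents that add atoms: none
Why: Intramolecular Friedel–Crafts acylation; the only free position next to the chain is ortho to a methoxy group, so a single indanone can form, and Eaton's reagent avoids the aryl ether cleavage that AlCl3 would risk.

Step 4
Reactants: 6 4,6,7-trimethoxy-2,3-dihydro-1H-inden-1-one; 7 4-bromo-1,2-dimethoxybenzene
Product: 10 3-(3,4-dimethoxyphenyl)-4,5,7-trimethoxy-1H-indene, via Grignard reagent 8 (not isolated), via tertiary alcohol 9 (not isolated)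
Conditions: 7, Mg, THF, reflux; add 6, THF, 0 °C to rt; 2 M aq. HCl; then p-TsOH (cat.), PhMe, 50 °C
Reagents that add atoms: none
Why: Grignard addition to the ketone followed by acid-induced E1 dehydration of the tertiary, doubly benzylic alcohol 9; the double bond should end up conjugated with both rings as the 3-aryl-1H-indene, and the stereocentre of 9 disappears.

Step 5
Reactants: 10 3-(3,4-dimethoxyphenyl)-4,5,7-trimethoxy-1H-indene
Product: 12 2-[2-(3,4-dimethoxybenzoyl)-3,4,6-trimethoxyphenyl]acetaldehyde, via cis-diol 11 (not isolated)
Conditions: OsO4 (cat.), NaIO4, 2,6-lutidine, dioxane/H2O, rt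
Reagents that add atoms: OsO4, O=[Os](=O)(=O)=O (delivers the two oxygen atoms, turned over by the periodate); NaIO4, [Na+].[O-]I(=O)(=O)=O
Why: Lemieux–Johnson oxidation: syn dihydroxylation of the only alkene and periodate cleavage of the diol 11 turn C3 into the diaryl ketone and C2 into the aldehyde; 2,6-lutidine holds back the α-hydroxy ketone side path, and OsO4 does not touch the arenes.

Step 6
Reactants: 12 2-[2-(3,4-dimethoxybenzoyl)-3,4,6-trimethoxyphenyl]acetaldehyde
Product: 13 2-[2-(3,4-dimethoxybenzoyl)-3,4,6-trimethoxyphenyl]acetic acid
Conditions: NaClO2, NaH2PO4, 2-methyl-2-butene, t-BuOH/H2O, 0 °C to rt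
Reagents that add atoms: NaClO2, [Na+].[O-]Cl=O
Why: Pinnick oxidation of the aldehyde; 2-methyl-2-butene traps the HOCl that would otherwise chlorinate the methoxylated rings, and the diaryl ketone is inert.

Step 7
Reactants: 13 2-[2-(3,4-dimethoxybenzoyl)-3,4,6-trimethoxyphenyl]acetic acid
Product: 15 1-(3,4-dimethoxyphenyl)-5,7,8-trimethoxy-3H-2-benzopyran-3-one, via mixed anhydride 14 (not isolated)
Conditions: Ac2O, 120 °C, Ar, short time; evaporate, azeotrope with PhMe, crystallise under anhydrous conditions
Reagents that add atoms: none
Why: Cyclodehydration of an o-aroylphenylacetic acid, the standard entry to 1-aryl-2-benzopyran-3-ones: the mixed anhydride 14 enolises, the ketone oxygen closes onto the activated acyl carbon, and loss of acetic acid gives the ortho-quinoid lactone. The 1-aryl group and the methoxy donors should make 15 stable enough to isolate; every trace of acetic acid must be removed because 19 adds carboxylic acids.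

Step 8
Reactants: 16 2-chloro-1,1-dimethoxyethane
Product: 19 methoxyacetylene (methoxyethyne), via chlorovinyl ether 17 (not isolated), via sodium methoxyacetylide 18 (not isolated)
Conditions: NaNH2 (3 equiv), liq. NH3, −33 °C; evaporate NH3; sat. aq. NaCl, −20 °C; distil into cold PhMe, dry over K2CO3
Reagents that add atoms: none
Why: Twofold base-induced elimination (methanol, then HCl) from the α-chloroacetal, a classical preparation of alkoxyacetylenes; the third equivalent of NaNH2 holds the product as its sodium salt 18 until the cold aqueous quench.

Step 9
Reactants: 15 1-(3,4-dimethoxyphenyl)-5,7,8-trimethoxy-3H-2-benzopyran-3-one; 19 methoxyacetylene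
Product: 21 8-(3,4-dimethoxyphenyl)-1,2,4,6-tetramethoxynaphthalene, via bridged lactone 20 (not isolated)
Conditions: 19 (5 equiv, PhMe solution), PhMe, sealed tube, 80 to 110 °C, Ar, dark, acid-free glassware
Reagents that add atoms: none
Why: Proposed new method: the closest known reaction type is the Diels–Alder addition of 1-aryl-2-benzopyran-3-ones to electron-poor alkynes with loss of CO2 to give 1-arylnaphthalenes, together with the decarboxylative additions of monocyclic 2-pyranones to ynamines; using an ynol ether on the benzopyranone is the untested part. Pyranone 15 is an ortho-quinodimethane with a narrow frontier-orbital gap, so it can act as the acceptor toward the electron-rich alkyne 19: the nucleophilic CH terminus of 19 should bond to C1, the oxocarbenium-like terminus next to the ring oxygen, and the oxygen-bearing alkyne carbon to C4, the enolate-like carbon α to the lactone carbonyl, probably with the C1 bond running ahead (asynchronous, or through a short-lived zwitterion of an arylacetate enolate and an alkoxy-stabilised vinyl cation). Ring B is closed by an intermolecular [4+2] cycloaddition across C1 and C4, which forms the C7–C8 and C5–C6 bonds and gives the 2-oxabicyclo[2.2.2]octadiene 20; a cycloreversion then expels CO2, so that ring B appears directly as an arene and the benzo ring regains its sextet, which is the driving force. The two bridgehead stereocentres of 20 are tied to each other by the bicycle and vanish on decarboxylation, so no stereocontrol is called for. The selectivity needed is regiochemical, methoxy on C6 and not on C7, and two features of 15 secure it: the polarity match just described, and the fact that only the unsubstituted alkyne carbon fits next to C1, which carries ring C and is flanked by the peri methoxy group. The medium is kept free of acid and water because 19 adds carboxylic acids and hydrates readily, and 19 has no retro-ene path to a ketene of the kind open to higher alkyl ynol ethers.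

Step 10
Reactants: 21 8-(3,4-dimethoxyphenyl)-1,2,4,6-tetramethoxynaphthalene
Product: 22 8-(3,4-dimethoxyphenyl)-2,6-dimethoxynaphthalene-1,4-dione
Conditions: (NH4)2Ce(NO3)6 (2.5 equiv), MeCN/H2O, 0 °C
Reagents that add atoms: water, O
Why: Oxidative demethylation of a para-dimethoxyarene: two one-electron oxidations by tetravalent cerium, attack of water at C1 and C4 and loss of two molecules of methanol should give the 1,4-quinone. Ring A is by far the most electron-rich ring and its para pair should react in preference to the ortho pair, so the C2 methoxy group survives as the vinylogous ester; ring C has no para-related oxygen pair and should be left alone at 0 °C.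

## Compound list

1 | 2,4,5-trimethoxybenzaldehyde | COc1cc(OC)c(C=O)cc1OC | starting material
2 | malonic acid | OC(=O)CC(=O)O | starting material
3 | 2-[(2,4,5-trimethoxyphenyl)methylidene]propanedioic acid | COc1cc(OC)c(C=C(C(=O)O)C(=O)O)cc1OC | intermediate
4 | (E)-3-(2,4,5-trimethoxyphenyl)prop-2-enoic acid | COc1cc(OC)c(/C=C/C(=O)O)cc1OC | intermediate
5 | 3-(2,4,5-trimethoxyphenyl)propanoic acid | COc1cc(OC)c(CCC(=O)O)cc1OC | intermediate
6 | 4,6,7-trimethoxy-2,3-dihydro-1H-inden-1-one | O=C1CCc2c(OC)cc(OC)c(OC)c12 | intermediate
7 | 4-bromo-1,2-dimethoxybenzene | COc1ccc(Br)cc1OC | starting material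
8 | (3,4-dimethoxyphenyl)magnesium bromide | COc1ccc([Mg]Br)cc1OC | intermediate
9 | 1-(3,4-dimethoxyphenyl)-4,6,7-trimethoxy-2,3-dihydro-1H-inden-1-ol (racemic) | OC1(c2ccc(OC)c(OC)c2)CCc2c(OC)cc(OC)c(OC)c12 | intermediate
10 | 3-(3,4-dimethoxyphenyl)-4,5,7-trimethoxy-1H-indene | COc1ccc(cc1OC)C1=CCc2c(OC)cc(OC)c(OC)c12 | intermediate
11 | cis-1-(3,4-dimethoxyphenyl)-4,6,7-trimethoxy-2,3-dihydro-1H-indene-1,2-diol (racemic, hydroxy groups cis, one enantiomer drawn) | O[C@H]1Cc2c(OC)cc(OC)c(OC)c2[C@]1(O)c1ccc(OC)c(OC)c1 | intermediate
12 | 2-[2-(3,4-dimethoxybenzoyl)-3,4,6-trimethoxyphenyl]acetaldehyde | O=CCc1c(OC)cc(OC)c(OC)c1C(=O)c1ccc(OC)c(OC)c1 | intermediate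
13 | 2-[2-(3,4-dimethoxybenzoyl)-3,4,6-trimethoxyphenyl]acetic acid | OC(=O)Cc1c(OC)cc(OC)c(OC)c1C(=O)c1ccc(OC)c(OC)c1 | intermediate
14 | acetic 2-[2-(3,4-dimethoxybenzoyl)-3,4,6-trimethoxyphenyl]acetic anhydride | CC(=O)OC(=O)Cc1c(OC)cc(OC)c(OC)c1C(=O)c1ccc(OC)c(OC)c1 | intermediate
15 | 1-(3,4-dimethoxyphenyl)-5,7,8-trimethoxy-3H-2-benzopyran-3-one | O=C1C=C2C(OC)=CC(OC)=C(OC)C2=C(c2ccc(OC)c(OC)c2)O1 | intermediate
16 | 2-chloro-1,1-dimethoxyethane | COC(CCl)OC | starting material
17 | 1-chloro-2-methoxyethene (E/Z mixture) | COC=CCl | intermediate
18 | sodium methoxyacetylide | [Na+].[C-]#COC | intermediate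
19 | methoxyacetylene (methoxyethyne) | COC#C | intermediate
20 | bridged lactone: the 2-oxabicyclo[2.2.2]octadienone from addition of 19 across C1 and C4 of 15, aryl on the O-bearing bridgehead, methoxy on the alkene carbon next to the CH bridgehead (racemic, one enantiomer drawn) | O=C1O[C@]2(c3ccc(OC)c(OC)c3)C=C(OC)[C@H]1c1c(OC)cc(OC)c(OC)c12 | intermediate
21 | 8-(3,4-dimethoxyphenyl)-1,2,4,6-tetramethoxynaphthalene | COc1cc(OC)c2cc(OC)cc(-c3ccc(OC)c(OC)c3)c2c1OC | intermediate
22 | 8-(3,4-dimethoxyphenyl)-2,6-dimethoxynaphthalene-1,4-dione | COC1=CC(=O)c2cc(OC)cc(-c3ccc(OC)c(OC)c3)c2C1=O | target

## Step count and risks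

Total step count: 10. Longest linear sequence: 9 (steps 1 to 7, 9 and 10, from aldehyde 1); step 8 supplies 19 in a one-step side branch.

Step 9 (key step, proposed new method). Pyranone 15 carries three donor groups and 19 is itself electron-rich, so the cycloaddition may be slow. At the temperature then needed, dimerisation or hydrolysis of 15 and oligomerisation of 19 could outrun ring formation. A reversed orientation, which would place the methoxy group on C7, is the second possible failure. The fallback uses known chemistry only, sets out from keto aldehyde 12 and returns at 21. Aldehyde-selective methyl transfer to 12 (MeTi(OiPr)3, THF, −30 °C) should give the secondary alcohol (3,4-dimethoxyphenyl)[2-(2-hydroxypropyl)-3,5,6-trimethoxyphenyl]methanone F1. Dess–Martin oxidation would give the methyl ketone 1-[2-(3,4-dimethoxybenzoyl)-3,4,6-trimethoxyphenyl]propan-2-one F2. Base (KOH, EtOH, reflux) should then bring about an intramolecular aldol condensation of the methyl enolate onto the diaryl ketone, with dehydration and tautomerisation to 4-(3,4-dimethoxyphenyl)-5,6,8-trimethoxynaphthalen-2-ol F3. Methylation (MeI, K2CO3, acetone) gives 21. In this path the C6 oxygen is the former methyl ketone carbonyl, so the regiochemistry is fixed by connectivity.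

Step 7. The ortho-quinoid lactone may revert to 13 with moisture or dimerise during concentration and crystallisation, and acetic acid carried over would consume 19. The fallback sets out from 13 and returns at 15 without isolating it. The acid is converted into 2-[2-(3,4-dimethoxybenzoyl)-3,4,6-trimethoxyphenyl]acetyl chloride F4 ((COCl)2, cat. DMF, CH2Cl2, 0 °C). Et3N in PhMe at 0 °C then removes HCl, and the resulting aroyl-substituted aryl ketene should close to 15 by oxa-6π electrocyclisation. The solution is filtered from the ammonium salt under argon and used directly in step 9.

Step 4. The basic Grignard reagent may enolise the indanone, whose carbonyl is also shielded by the neighbouring C7 methoxy group, so that 6 is recovered after work-up. The fallback sets out from 6 and returns at 10, and uses the enolisation instead of fighting it. KN(SiMe3)2 (THF, −78 °C) and PhN(SO2CF3)2 should give 4,5,7-trimethoxy-1H-inden-3-yl trifluoromethanesulfonate F5. Suzuki–Miyaura coupling with (3,4-dimethoxyphenyl)boronic acid (Pd(PPh3)4, a zerovalent palladium complex, K2CO3, dioxane/H2O, 80 °C) then gives 10.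

Step 5. Aldehyde 12 is an arylacetaldehyde with acidic benzylic hydrogens; enolisation, self-condensation or over-oxidation in the aqueous oxidising medium could erode it, and slow glycol cleavage could divert material to an α-hydroxy ketone. The fallback sets out from 10, returns at 13 and so bypasses both 12 and step 6. Dihydroxylation with OsO4 (cat.) and N-methylmorpholine N-oxide gives diol 11, which is isolated. Oxidation of its secondary alcohol (SO3·pyridine, DMSO, Et3N) should give 1-(3,4-dimethoxyphenyl)-1-hydroxy-4,6,7-trimethoxy-1,3-dihydro-2H-inden-2-one F6. NaIO4 in MeOH/H2O cleaves this α-ketol between C1 and C2 to the diaryl ketone and the carboxylic acid, which is 13.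

Step 10. Loss of the C1/C2 methyl pair would give an ortho-quinone in competition with the para-quinone, and radical-cation coupling or attack on ring C could also lower the return; the product itself is sensitive to excess oxidant. The fallback sets out from 21 and returns at 22. Anodic oxidation in KOH/MeOH (Pt electrodes, undivided cell, 0 °C) should give the quinone bisketal 8-(3,4-dimethoxyphenyl)-1,1,2,4,4,6-hexamethoxy-1,4-dihydronaphthalene F7. Mild aqueous acid (AcOH/H2O) hydrolyses both ketals to 22; because both ketal carbons become carbonyl groups, the para-quinone is the only possible outcome.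

## Further compounds

F1 | step 9 | (3,4-dimethoxyphenyl)[2-(2-hydroxypropyl)-3,5,6-trimethoxyphenyl]methanone (racemic) | CC(O)Cc1c(OC)cc(OC)c(OC)c1C(=O)c1ccc(OC)c(OC)c1
F2 | step 9 | 1-[2-(3,4-dimethoxybenzoyl)-3,4,6-trimethoxyphenyl]propan-2-one | CC(=O)Cc1c(OC)cc(OC)c(OC)c1C(=O)c1ccc(OC)c(OC)c1
F3 | step 9 | 4-(3,4-dimethoxyphenyl)-5,6,8-trimethoxynaphthalen-2-ol | COc1cc(OC)c2cc(O)cc(-c3ccc(OC)c(OC)c3)c2c1OC
F4 | step 7 | 2-[2-(3,4-dimethoxybenzoyl)-3,4,6-trimethoxyphenyl]acetyl chloride | O=C(Cl)Cc1c(OC)cc(OC)c(OC)c1C(=O)c1ccc(OC)c(OC)c1
F5 | step 4 | 4,5,7-trimethoxy-1H-inden-3-yl trifluoromethanesulfonate | COc1cc(OC)c(OC)c2c1CC=C2OS(=O)(=O)C(F)(F)F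
F6 | step 5 | 1-(3,4-dimethoxyphenyl)-1-hydroxy-4,6,7-trimethoxy-1,3-dihydro-2H-inden-2-one (racemic) | O=C1Cc2c(OC)cc(OC)c(OC)c2C1(O)c1ccc(OC)c(OC)c1
F7 | step 10 | 8-(3,4-dimethoxyphenyl)-1,1,2,4,4,6-hexamethoxy-1,4-dihydronaphthalene | COC1=CC(OC)(OC)c2cc(OC)cc(-c3ccc(OC)c(OC)c3)c2C1(OC)OC
A1 | alternative 1 | 2-methoxycyclohexa-2,5-diene-1,4-dione (2-methoxy-1,4-benzoquinone) | COC1=CC(=O)C=CC1=O
A2 | alternative 1 | tert-butyl{[(3E)-4-(3,4-dimethoxyphenyl)buta-1,3-dien-2-yl]oxy}dimethylsilane | C=C(O[Si](C)(C)C(C)(C)C)/C=C/c1ccc(OC)c(OC)c1
A3 | alternative 1 | 6-(tert-butyldimethylsilyloxy)-8-(3,4-dimethoxyphenyl)-2-methoxy-4a,5,8,8a-tetrahydronaphthalene-1,4-dione (racemic endo adduct, H at C4a, C8 and C8a all cis, one enantiomer drawn) | COC1=CC(=O)[C@H]2CC(O[Si](C)(C)C(C)(C)C)=C[C@@H](c3ccc(OC)c(OC)c3)[C@H]2C1=O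
A4 | alternative 2 | 2-[1-(3,4-dimethoxyphenyl)ethenyl]-6-methoxycyclohexa-2,5-diene-1,4-dione | COC1=CC(=O)C=C(C(=C)c2ccc(OC)c(OC)c2)C1=O
A5 | alternative 2 | 1,1-dimethoxyethene | C=C(OC)OC
A6 | alternative 2 | 8-(3,4-dimethoxyphenyl)-2,6,6-trimethoxy-5,6-dihydronaphthalene-1,4-diol | COc1cc(O)c2c(c1O)C(c1ccc(OC)c(OC)c1)=CC(OC)(OC)C2
A7 | alternative 3 | 2-(2,4,5-trimethoxyphenyl)acetyl chloride | COc1cc(OC)c(CC(=O)Cl)cc1OC
A8 | alternative 3 | 4-ethynyl-1,2-dimethoxybenzene | C#Cc1ccc(OC)c(OC)c1
A9 | alternative 3 | 4-(3,4-dimethoxyphenyl)-5,6,8-trimethoxynaphthalen-2-ol | COc1cc(OC)c2cc(O)cc(-c3ccc(OC)c(OC)c3)c2c1OC
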